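**Plan**
- Cuts, in retrosynthetic order: the three O–benzyl bonds; ring C at O1–C2 and C2–C3 (C2 is a one-carbon insert into a 2-hydroxydeoxybenzoin); C3–C4 (ring B benzylzinc plus ring A aroyl chloride); ring B at C1'–C6'; the open chain at C5'–C6' and C3'–C4'.
- Enabling feature: ring B has meta oxygens at C2' and C4', a carbon substituent at C1' and an alkyl chain at C6'. This is the 6-alkylresorcylate (orsellinate) pattern of a folded tetracarbonyl chain. C5' with its OMe is simply the methine between two chain ketones.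
- Forward order: side-chain amide plus methoxy keto-dioxinone give the diketo-dioxinone. Ring B then forms by aldol aromatization and its masked carboxyl carbon is reduced to the benzylic carbon (future C3). Ring A arrives ready-made from 2,4-dihydroxybenzoic acid, and ring C closes last.
- Stereochemistry: the target has no stereocentre. The transient centres of the chain and of the aldol adduct all become sp2 carbons on aromatization.

Key step: step 5

Remark: "hydrate" is taken as the covalent tertiary alcohol of the C6' chain, as drawn in the SMILES. The hindered C3–C1' axis carries no descriptor and is treated as configurationally unassigned.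

**Step 1**
Reactants: 1 5,5-dimethyloxolan-2-one
Product: 2 4-hydroxy-N-methoxy-N,4-dimethylpentanamide
Conditions: MeNH(OMe)·HCl, AlMe3, CH2Cl2, 0 °C to rt; aq. potassium sodium tartrate; used crude
Reagents that add atoms: N,O-dimethylhydroxylamine hydrochloride, CNOC.Cl
Why: Weinreb amidation of a lactone with the aluminium amide is a standard ring opening, and the neutral work-up with direct use of crude 2 should forestall relactonization.

**Step 2**
Reactants: 2 4-hydroxy-N-methoxy-N,4-dimethylpentanamide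
Product: 3 N-methoxy-N,4-dimethyl-4-(triethylsilyloxy)pentanamide
Conditions: Et3SiOTf, 2,6-lutidine, CH2Cl2, 0 °C
Reagents that add atoms: triethylsilyl trifluoromethanesulfonate, CC[Si](CC)(CC)OS(=O)(=O)C(F)(F)F
Why: Silyl triflate with lutidine is the usual silylation of hindered tertiary alcohols, and the resulting ether should tolerate strong base, hydride and zinc yet leave with fluoride.

**Step 3**
Reactants: 4 2,2,6-trimethyl-4H-1,3-dioxin-4-one; 5 methoxyacetyl chloride
Product: 7 6-(3-methoxy-2-oxopropyl)-2,2-dimethyl-4H-1,3-dioxin-4-one, via lithium dienolate 6 (not isolated)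
Conditions: 4 (2 equiv), LiN(SiMe3)2 (2 equiv), THF, −78 °C; 5 (1 equiv), −78 °C; 1 M HCl
Reagents that add atoms: none
Why: γ-Selective C-acylation of the dioxinone dienolate by an acid chloride (vinylogous Claisen condensation) is well established, and the second equivalent of 6 takes up the acidic proton of 7 so that acylation stops after one event.

**Step 4**
Reactants: 7 6-(3-methoxy-2-oxopropyl)-2,2-dimethyl-4H-1,3-dioxin-4-one; 3 N-methoxy-N,4-dimethyl-4-(triethylsilyloxy)pentanamide
Product: 9 6-[3-methoxy-7-methyl-2,4-dioxo-7-(triethylsilyloxy)octyl]-2,2-dimethyl-4H-1,3-dioxin-4-one (racemic), via dilithium dianion 8 (not isolated)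
Conditions: LiN(iPr)2 (2.2 equiv), THF, −78 to −40 °C; 3, −78 to −10 °C; AcOH quench
Reagents that add atoms: none
Why: In this Harris–Weiler type dianion acylation the last-formed, most basic carbanion (the methoxy-bearing carbon, future C5') reacts, and the Weinreb amide holds the adduct as a lithium chelate until the quench, which excludes over-addition.

**Step 5**
Reactants: 9 6-[3-methoxy-7-methyl-2,4-dioxo-7-(triethylsilyloxy)octyl]-2,2-dimethyl-4H-1,3-dioxin-4-one
Product: 11 7-hydroxy-6-methoxy-2,2-dimethyl-5-[3-methyl-3-(triethylsilyloxy)butyl]-4H-1,3-benzodioxin-4-one, via cyclic aldol adduct 10 (not isolated)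
Conditions: Et3N (excess), CH2Cl2, rt
Reagents that add atoms: none
Why: Et3N removes a proton from the doubly activated CH2 between the dioxinone and the C4' ketone, the vinylogous dienolate attacks the C6' ketone through dioxinone C5 (future C1') to give 10, and 10 loses water by E1cB through its C5' hydrogen and then enolizes through C3'–H to the C4' phenol, so the C1'–C6' bond and ring B arise in one operation. The closest known reaction type is the base-induced aldol aromatization of diketo-dioxinones to acetonide-masked 6-alkylresorcylates, the laboratory counterpart of polyketide folding. The one new ring closes in a favoured 6-(enolexo)-exo-trig mode from dioxinone C5 and C6 plus four chain carbons. No stereocentre is retained, since the enolizable C5' centre of 9 and both centres of 10 end as aromatic carbons. The step needs C-aldol in place of Claisen, lactone or pyranone closure and a single fold: the acetonide offers no free ester or acid and releases no acylketene at room temperature, the doubly activated C3' methylene could reach the C6' ketone only through a four-membered ring, and the side-chain CH2 beside the C6' ketone is too weakly acidic for Et3N. The C5' methoxy group should help, because 2-substituted 1,3-diketones are less enolized and the C6' carbonyl is inductively activated.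

**Step 6**
Reactants: 11 7-hydroxy-6-methoxy-2,2-dimethyl-5-[3-methyl-3-(triethylsilyloxy)butyl]-4H-1,3-benzodioxin-4-one
Product: 12 7-(benzyloxy)-6-methoxy-2,2-dimethyl-5-[3-methyl-3-(triethylsilyloxy)butyl]-4H-1,3-benzodioxin-4-one
Conditions: BnBr, K2CO3, DMF, rt
Reagents that add atoms: benzyl bromide, BrCc1ccccc1
Why: Williamson etherification of the only free phenol under anhydrous carbonate conditions should leave the acetonide lactone and the silyl ether untouched.

**Step 7**
Reactants: 12 7-(benzyloxy)-6-methoxy-2,2-dimethyl-5-[3-methyl-3-(triethylsilyloxy)butyl]-4H-1,3-benzodioxin-4-one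
Product: 13 5-(benzyloxy)-2-(hydroxymethyl)-4-methoxy-3-[3-methyl-3-(triethylsilyloxy)butyl]phenol
Conditions: LiAlH4, THF, 0 °C to rt; aq. potassium sodium tartrate
Reagents that add atoms: none
Why: Hydride reduction of an acetonide-masked salicylate takes the lactone carbonyl to CH2OH while the ketal fragment collapses and frees the C2' phenol, with benzyl, methyl and silyl ethers inert.

**Step 8**
Reactants: 13 5-(benzyloxy)-2-(hydroxymethyl)-4-methoxy-3-[3-methyl-3-(triethylsilyloxy)butyl]phenol
Product: 14 {4,6-bis(benzyloxy)-3-methoxy-2-[3-methyl-3-(triethylsilyloxy)butyl]phenyl}methanol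
Conditions: BnBr, K2CO3, acetone, 50 °C
Reagents that add atoms: benzyl bromide, BrCc1ccccc1
Why: This Williamson etherification is chemoselective because carbonate deprotonates the phenol but not the benzylic alcohol, and the temperature stays well below that needed for quinone methide formation.

**Step 9**
Reactants: 14 {4,6-bis(benzyloxy)-3-methoxy-2-[3-methyl-3-(triethylsilyloxy)butyl]phenyl}methanol
Product: 16 1,5-bis(benzyloxy)-2-(chloromethyl)-4-methoxy-3-[3-methyl-3-(triethylsilyloxy)butyl]benzene, via benzylic mesylate 15 (not isolated)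
Conditions: MsCl, Et3N, CH2Cl2, −10 °C to rt; cold aq. NaHCO3 wash; used at once
Reagents that add atoms: methanesulfonyl chloride, CS(=O)(=O)Cl
Why: Mesylation of an electron-rich benzylic alcohol is followed at once by nucleophilic displacement by the liberated chloride, and the amine buffer keeps acid away from the silyl ether.

**Step 10**
Reactants: 17 2,4-dihydroxybenzoic acid
Product: 18 4-(benzyloxy)-2-hydroxybenzoic acid
Conditions: BnBr (1 equiv), KOH (2 equiv), EtOH–H2O, reflux; HCl to pH 2
Reagents that add atoms: benzyl bromide, BrCc1ccccc1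
Why: In this Williamson etherification only the 4-phenoxide is a good nucleophile in aqueous alcoholic KOH, since the 2-OH stays hydrogen-bonded to the carboxylate and any benzyl ester is saponified in the same medium.

**Step 11**
Reactants: 18 4-(benzyloxy)-2-hydroxybenzoic acid
Product: 19 tert-butyldimethylsilyl 4-(benzyloxy)-2-(tert-butyldimethylsilyloxy)benzoate
Conditions: tBuMe2SiCl (2.5 equiv), imidazole, DMF, rt
Reagents that add atoms: tert-butyl(chloro)dimethylsilane, CC(C)(C)[Si](C)(C)Cl
Why: Imidazole-promoted silylation covers both the acid and the ortho phenol of a salicylic acid, giving ring A an ortho protecting group that is orthogonal to the benzyl ethers.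

**Step 12**
Reactants: 19 tert-butyldimethylsilyl 4-(benzyloxy)-2-(tert-butyldimethylsilyloxy)benzoate
Product: 20 4-(benzyloxy)-2-(tert-butyldimethylsilyloxy)benzoyl chloride
Conditions: (COCl)2, DMF (cat.), CH2Cl2, 0 °C to rt; volatiles removed
Reagents that add atoms: oxalyl chloride, O=C(Cl)C(=O)Cl
Why: Vilsmeier-type activation turns a silyl ester into the acid chloride under neutral conditions without releasing HCl, so the aryl silyl ether should stay in place.

**Step 13**
Reactants: 16 1,5-bis(benzyloxy)-2-(chloromethyl)-4-methoxy-3-[3-methyl-3-(triethylsilyloxy)butyl]benzene; 20 4-(benzyloxy)-2-(tert-butyldimethylsilyloxy)benzoyl chloride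
Product: 22 1-[4-(benzyloxy)-2-(tert-butyldimethylsilyloxy)phenyl]-2-{4,6-bis(benzyloxy)-3-methoxy-2-[3-methyl-3-(triethylsilyloxy)butyl]phenyl}ethan-1-one, via benzylzinc chloride 21 (not isolated)
Conditions: 16, Zn dust, LiCl, THF, 0 to 25 °C; then 20, Pd(PPh3)4 (5 mol %), THF, 0 °C to rt
Reagents that add atoms: none
Why: LiCl-assisted zinc insertion into a benzylic chloride followed by Negishi acylation under zerovalent palladium catalysis forms the C3–C4 bond, tolerates all the ethers and stops at the ketone.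

**Step 14**
Reactants: 22 1-[4-(benzyloxy)-2-(tert-butyldimethylsilyloxy)phenyl]-2-{4,6-bis(benzyloxy)-3-methoxy-2-[3-methyl-3-(triethylsilyloxy)butyl]phenyl}ethan-1-one
Product: 23 1-[4-(benzyloxy)-2-hydroxyphenyl]-2-[4,6-bis(benzyloxy)-2-(3-hydroxy-3-methylbutyl)-3-methoxyphenyl]ethan-1-one
Conditions: Bu4NF (3 equiv), THF, 0 °C to rt; water
Reagents that add atoms: none
Why: Fluoride desilylation clears both silicon groups at once and frees only the ring A ortho phenol, while the benzylated C2' oxygen of ring B cannot condense with the ketone to a benzofuran.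

**Step 15**
Reactants: 23 1-[4-(benzyloxy)-2-hydroxyphenyl]-2-[4,6-bis(benzyloxy)-2-(3-hydroxy-3-methylbutyl)-3-methoxyphenyl]ethan-1-one
Product: 25 7-(benzyloxy)-3-[4,6-bis(benzyloxy)-2-(3-hydroxy-3-methylbutyl)-3-methoxyphenyl]-4H-chromen-4-one, via enaminone 24 (not isolated)
Conditions: Me2NCH(OMe)2, toluene, 80 °C
Reagents that add atoms: N,N-dimethylformamide dimethyl acetal, COC(OC)N(C)C
Why: This is the classical isoflavone synthesis from a 2-hydroxydeoxybenzoin, in which aminomethylenation of the active CH2 supplies C2 and the chelated phenol then displaces dimethylamine by addition–elimination to close ring C.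

**Step 16**
Reactants: 25 7-(benzyloxy)-3-[4,6-bis(benzyloxy)-2-(3-hydroxy-3-methylbutyl)-3-methoxyphenyl]-4H-chromen-4-one
Product: 26 kwakhurin hydrate (3-[4,6-dihydroxy-2-(3-hydroxy-3-methylbutyl)-3-methoxyphenyl]-7-hydroxy-4H-chromen-4-one)
Conditions: H2 (1 atm), Pd/C, EtOAc–MeOH, rt; stopped after uptake of three equivalents
Reagents that add atoms: none
Why: Catalytic hydrogenolysis removes the three aryl benzyl ethers under neutral conditions that spare the tertiary alcohol, and the C2–C3 double bond is shielded by the doubly ortho-substituted ring B.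

**Compound list**
1 | 5,5-dimethyloxolan-2-one | CC1(C)CCC(=O)O1 | starting material
2 | 4-hydroxy-N-methoxy-N,4-dimethylpentanamide | CON(C)C(=O)CCC(C)(C)O | intermediate
3 | N-methoxy-N,4-dimethyl-4-(triethylsilyloxy)pentanamide | CON(C)C(=O)CCC(C)(C)O[Si](CC)(CC)CC | intermediate
4 | 2,2,6-trimethyl-4H-1,3-dioxin-4-one | CC1=CC(=O)OC(C)(C)O1 | starting material
5 | methoxyacetyl chloride | COCC(=O)Cl | starting material
6 | lithium dienolate of 4 (lithium 2,2-dimethyl-6-methylidene-1,3-dioxin-4-olate) | [Li+].C=C1C=C([O-])OC(C)(C)O1 | intermediate (not isolated)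
7 | 6-(3-methoxy-2-oxopropyl)-2,2-dimethyl-4H-1,3-dioxin-4-one | COCC(=O)CC1=CC(=O)OC(C)(C)O1 | intermediate
8 | dilithium dianion of 7 (bis-enolate form) | [Li+].[Li+].COC=C([O-])C=C1C=C([O-])OC(C)(C)O1 | intermediate (not isolated)
9 | 6-[3-methoxy-7-methyl-2,4-dioxo-7-(triethylsilyloxy)octyl]-2,2-dimethyl-4H-1,3-dioxin-4-one (racemic, enolizable centre) | CC1(C)OC(=O)C=C(CC(=O)C(OC)C(=O)CCC(C)(C)O[Si](CC)(CC)CC)O1 | intermediate
10 | 5-hydroxy-6-methoxy-2,2-dimethyl-5-[3-methyl-3-(triethylsilyloxy)butyl]-5,6-dihydro-4H-1,3-benzodioxine-4,7(8H)-dione (diastereomer mixture, both centres lost) | COC1C(=O)CC2=C(C(=O)OC(C)(C)O2)C1(O)CCC(C)(C)O[Si](CC)(CC)CC | intermediate (not isolated)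
11 | 7-hydroxy-6-methoxy-2,2-dimethyl-5-[3-methyl-3-(triethylsilyloxy)butyl]-4H-1,3-benzodioxin-4-one | COc1c(O)cc2OC(C)(C)OC(=O)c2c1CCC(C)(C)O[Si](CC)(CC)CC | intermediate
12 | 7-(benzyloxy)-6-methoxy-2,2-dimethyl-5-[3-methyl-3-(triethylsilyloxy)butyl]-4H-1,3-benzodioxin-4-one | COc1c(OCc3ccccc3)cc2OC(C)(C)OC(=O)c2c1CCC(C)(C)O[Si](CC)(CC)CC | intermediate
13 | 5-(benzyloxy)-2-(hydroxymethyl)-4-methoxy-3-[3-methyl-3-(triethylsilyloxy)butyl]phenol | COc1c(OCc2ccccc2)cc(O)c(CO)c1CCC(C)(C)O[Si](CC)(CC)CC | intermediate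
14 | {4,6-bis(benzyloxy)-3-methoxy-2-[3-methyl-3-(triethylsilyloxy)butyl]phenyl}methanol | COc1c(OCc2ccccc2)cc(OCc2ccccc2)c(CO)c1CCC(C)(C)O[Si](CC)(CC)CC | intermediate
15 | {4,6-bis(benzyloxy)-3-methoxy-2-[3-methyl-3-(triethylsilyloxy)butyl]phenyl}methyl methanesulfonate | COc1c(OCc2ccccc2)cc(OCc2ccccc2)c(COS(C)(=O)=O)c1CCC(C)(C)O[Si](CC)(CC)CC | intermediate (not isolated)
16 | 1,5-bis(benzyloxy)-2-(chloromethyl)-4-methoxy-3-[3-methyl-3-(triethylsilyloxy)butyl]benzene | COc1c(OCc2ccccc2)cc(OCc2ccccc2)c(CCl)c1CCC(C)(C)O[Si](CC)(CC)CC | intermediate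
17 | 2,4-dihydroxybenzoic acid | O=C(O)c1ccc(O)cc1O | starting material
18 | 4-(benzyloxy)-2-hydroxybenzoic acid | O=C(O)c1ccc(OCc2ccccc2)cc1O | intermediate
19 | tert-butyldimethylsilyl 4-(benzyloxy)-2-(tert-butyldimethylsilyloxy)benzoate | CC(C)(C)[Si](C)(C)OC(=O)c1ccc(OCc2ccccc2)cc1O[Si](C)(C)C(C)(C)C | intermediate
20 | 4-(benzyloxy)-2-(tert-butyldimethylsilyloxy)benzoyl chloride | O=C(Cl)c1ccc(OCc2ccccc2)cc1O[Si](C)(C)C(C)(C)C | intermediate
21 | {4,6-bis(benzyloxy)-3-methoxy-2-[3-methyl-3-(triethylsilyloxy)butyl]benzyl}zinc chloride | COc1c(OCc2ccccc2)cc(OCc2ccccc2)c(C[Zn]Cl)c1CCC(C)(C)O[Si](CC)(CC)CC | intermediate (not isolated)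
22 | 1-[4-(benzyloxy)-2-(tert-butyldimethylsilyloxy)phenyl]-2-{4,6-bis(benzyloxy)-3-methoxy-2-[3-methyl-3-(triethylsilyloxy)butyl]phenyl}ethan-1-one | COc1c(OCc2ccccc2)cc(OCc2ccccc2)c(CC(=O)c2ccc(OCc3ccccc3)cc2O[Si](C)(C)C(C)(C)C)c1CCC(C)(C)O[Si](CC)(CC)CC | intermediate
23 | 1-[4-(benzyloxy)-2-hydroxyphenyl]-2-[4,6-bis(benzyloxy)-2-(3-hydroxy-3-methylbutyl)-3-methoxyphenyl]ethan-1-one | COc1c(OCc2ccccc2)cc(OCc2ccccc2)c(CC(=O)c2ccc(OCc3ccccc3)cc2O)c1CCC(C)(C)O | intermediate
24 | 1-[4-(benzyloxy)-2-hydroxyphenyl]-2-[4,6-bis(benzyloxy)-2-(3-hydroxy-3-methylbutyl)-3-methoxyphenyl]-3-(dimethylamino)prop-2-en-1-one (alkene geometry of no consequence) | COc1c(OCc2ccccc2)cc(OCc2ccccc2)c(C(=CN(C)C)C(=O)c2ccc(OCc3ccccc3)cc2O)c1CCC(C)(C)O | intermediate (not isolated)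
25 | 7-(benzyloxy)-3-[4,6-bis(benzyloxy)-2-(3-hydroxy-3-methylbutyl)-3-methoxyphenyl]-4H-chromen-4-one | COc1c(OCc2ccccc2)cc(OCc2ccccc2)c(-c2coc3cc(OCc4ccccc4)ccc3c2=O)c1CCC(C)(C)O | intermediate
26 | kwakhurin hydrate, 3-[4,6-dihydroxy-2-(3-hydroxy-3-methylbutyl)-3-methoxyphenyl]-7-hydroxy-4H-chromen-4-one | COc1c(O)cc(O)c(-c2coc3cc(O)ccc3c2=O)c1CCC(C)(C)O | target

**Step count**
- Total: 16 steps.
- Longest linear sequence: 12 steps (1, 2, 4–9, 13–16).
- Side branches: step 3 and steps 10–12.

**Steps most likely to fail**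

*Step 4.*
- Risk: the methoxy-substituted carbanion is hindered. It may act as a base towards the α-CH2 of the amide, or trigger base-induced fragmentation of the N-methoxy amide, so that addition stalls and both partners are returned.
- Fallback: it sets out from 3 (with dianion 8) and comes back at 9, replacing acylation by aldol addition and oxidation.
- Amide 3 is reduced with iBu2AlH (THF, −78 °C) to 4-methyl-4-(triethylsilyloxy)pentanal F1.
- Dianion 8 adds to this much more electrophilic partner at −78 °C. This gives 6-[4-hydroxy-3-methoxy-7-methyl-2-oxo-7-(triethylsilyloxy)octyl]-2,2-dimethyl-4H-1,3-dioxin-4-one F2 as a diastereomer mixture of no consequence.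
- Dess–Martin periodinane in CH2Cl2 then oxidizes the carbinol to 9.

*Step 13.*
- Risk: the very electron-rich benzylic chloride may ionize and self-alkylate before or during zinc insertion. Wurtz-type homocoupling on the zinc surface may also consume the reagent.
- Fallback: it sets out from 14, avoids benzylic halide and organozinc altogether, and comes back at 25.
- MnO2 in CH2Cl2 gives 4,6-bis(benzyloxy)-3-methoxy-2-[3-methyl-3-(triethylsilyloxy)butyl]benzaldehyde F3.
- Claisen–Schmidt condensation with commercial 1-[4-(benzyloxy)-2-hydroxyphenyl]ethan-1-one (CC(=O)c1ccc(OCc2ccccc2)cc1O; KOH, EtOH) gives (E)-1-[4-(benzyloxy)-2-hydroxyphenyl]-3-{4,6-bis(benzyloxy)-3-methoxy-2-[3-methyl-3-(triethylsilyloxy)butyl]phenyl}prop-2-en-1-one F4.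
- Oxidative 1,2-aryl migration with Tl(NO3)3·3H2O in MeOH–HC(OMe)3 (trivalent thallium; favoured by the donor-rich migrating ring B) gives 1-[4-(benzyloxy)-2-hydroxyphenyl]-2-{4,6-bis(benzyloxy)-3-methoxy-2-[3-methyl-3-(triethylsilyloxy)butyl]phenyl}-3,3-dimethoxypropan-1-one F5.
- Aqueous HCl in MeOH closes ring C and removes the silyl ether to reach 25.
- In this variant the former carboxyl carbon ends as C2 instead of C3.

*Step 5.*
- Risk: enolization of the methoxy-diketone unit may blunt the C6' carbonyl. Ring closure then slows, and O-cyclization or silyl loss can compete.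
- Fallback: it sets out from 9 and comes back at 14. The same C1'–C6' aldol bond is kept, but the fold is run on the unmasked chain.
- Heating 9 in toluene at 110 °C with MeOH expels acetone by retro-[4+2]. The acylketene is trapped as methyl 6-methoxy-10-methyl-3,5,7-trioxo-10-(triethylsilyloxy)undecanoate F6.
- Cs2CO3 in MeOH and then AcOH folds this more acidic, conformationally free β-keto ester to methyl 4,6-dihydroxy-3-methoxy-2-[3-methyl-3-(triethylsilyloxy)butyl]benzoate F7.
- BnBr and K2CO3 in DMF at 60 °C cap both phenols to give methyl 4,6-bis(benzyloxy)-3-methoxy-2-[3-methyl-3-(triethylsilyloxy)butyl]benzoate F8.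
- LiAlH4 in THF then delivers 14.

**Further compounds**
F1 | step 4 | 4-methyl-4-(triethylsilyloxy)pentanal | O=CCCC(C)(C)O[Si](CC)(CC)CC
F2 | step 4 | 6-[4-hydroxy-3-methoxy-7-methyl-2-oxo-7-(triethylsilyloxy)octyl]-2,2-dimethyl-4H-1,3-dioxin-4-one (diastereomer mixture) | CC1(C)OC(=O)C=C(CC(=O)C(OC)C(O)CCC(C)(C)O[Si](CC)(CC)CC)O1
F3 | step 13 | 4,6-bis(benzyloxy)-3-methoxy-2-[3-methyl-3-(triethylsilyloxy)butyl]benzaldehyde | COc1c(OCc2ccccc2)cc(OCc2ccccc2)c(C=O)c1CCC(C)(C)O[Si](CC)(CC)CC
F4 | step 13 | (E)-1-[4-(benzyloxy)-2-hydroxyphenyl]-3-{4,6-bis(benzyloxy)-3-methoxy-2-[3-methyl-3-(triethylsilyloxy)butyl]phenyl}prop-2-en-1-one | COc1c(OCc2ccccc2)cc(OCc2ccccc2)c(/C=C/C(=O)c2ccc(OCc3ccccc3)cc2O)c1CCC(C)(C)O[Si](CC)(CC)CC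
F5 | step 13 | 1-[4-(benzyloxy)-2-hydroxyphenyl]-2-{4,6-bis(benzyloxy)-3-methoxy-2-[3-methyl-3-(triethylsilyloxy)butyl]phenyl}-3,3-dimethoxypropan-1-one (racemic) | COc1c(OCc2ccccc2)cc(OCc2ccccc2)c(C(C(OC)OC)C(=O)c2ccc(OCc3ccccc3)cc2O)c1CCC(C)(C)O[Si](CC)(CC)CC
F6 | step 5 | methyl 6-methoxy-10-methyl-3,5,7-trioxo-10-(triethylsilyloxy)undecanoate (racemic, enolizable) | COC(=O)CC(=O)CC(=O)C(OC)C(=O)CCC(C)(C)O[Si](CC)(CC)CC
F7 | step 5 | methyl 4,6-dihydroxy-3-methoxy-2-[3-methyl-3-(triethylsilyloxy)butyl]benzoate | COC(=O)c1c(O)cc(O)c(OC)c1CCC(C)(C)O[Si](CC)(CC)CC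
F8 | step 5 | methyl 4,6-bis(benzyloxy)-3-methoxy-2-[3-methyl-3-(triethylsilyloxy)butyl]benzoate | COC(=O)c1c(OCc2ccccc2)cc(OCc2ccccc2)c(OC)c1CCC(C)(C)O[Si](CC)(CC)CC
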